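**Retrosynthetic overview**

1. Target 24 ← C12–Br by invertive bromination of the all-cis C12 alcohol; the (Z)-enyne (C3=C4) by cross-metathesis; C5–Cl and C6–O by γ-chloroallylboration of a C6 aldehyde; C10–Cl from an enol triflate.
2. Oxocene ← key disconnection at C11–C12 and C7–C8: a four-carbon diene (C8–C11; 2-silyloxybutadiene as chloroprene surrogate) is inserted by nickel catalysis into the C12–C7 bond of oxetan-3-one 5 (formal [4+4], strain release).
3. Enabling feature: the ring oxygen O1 links C7 and C13, and C12 is a carbonyl-level carbon next to C13, so O1–C13–C12–C7 can be folded into a four-membered oxetan-3-one. Its strained C12(=O)–C7 bond, activated by the C7 ester (the future C6), is the bond that opens.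
4. Oxetanone 5 ← gold-catalysed alkyne oxidation/O–H insertion of γ-hydroxy ynoate 4 ← catalytic enantioselective alkynylation of propanal (sets C13; C7 and C12 are relayed from it, C5/C6 come from reagent control).
5. Ring order: oxetanone (step 2), then its expansion to the only ring of the target, the oxocene (step 3).

Key step: step 3

**Remarks**

- Atoms are numbered along the C15 chain of the target: C1 alkyne CH, C5 CHCl, C6 CHOAc, C7 and C13 on the ring oxygen, C10 CCl, C12 CHBr, C14–C15 ethyl. Ring compounds are named as oxocines (O1, C2 = C7, C5 = C10, C7 = C12, C8 = C13).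
- The ring alkene is cis within the ring; its CIP label is E because Cl or O outranks carbon at C10.
- Assumption: (S,S)-ProPhenol delivers the R carbinol in step 1, and the borane from (−)-α-pinene delivers 6S in step 9; if either facial sense proves opposite, the antipodal ligand or borane is used.
- Oxetanone 5 is formed and used as a mixture of epimers at the ester-bearing carbon (C7); both converge in step 3.

**Route**

Step 1
Reactants: 1 propanal; 2 methyl propiolate
Product: 4 methyl (4R)-4-hydroxyhex-2-ynoate, via methyl 3-(methylzincio)prop-2-ynoate 3 (not isolated)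
Conditions: Me2Zn (3 equiv), (S,S)-ProPhenol (10 mol %), Ph3P=O (20 mol %), toluene, 0 °C; aq NH4Cl
Reagents that add atoms: none
Why: Dinuclear zinc–ProPhenol catalysed enantioselective alkynylation of an aldehyde, in which the alkynylzinc 3 is delivered to one face of propanal inside the chiral bimetallic pocket and should set the C13 carbinol centre as R.

Step 2
Reactants: 4 methyl (4R)-4-hydroxyhex-2-ynoate
Product: 5 methyl (4R)-4-ethyl-3-oxooxetane-2-carboxylate (both C2 epimers)
Conditions: Ph3PAuNTf2 (5 mol %), 3,5-dichloropyridine N-oxide (2 equiv), ClCH2CH2Cl, rt to 40 °C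
Reagents that add atoms: 3,5-dichloropyridine N-oxide, [O-][n+]1cc(Cl)cc(Cl)c1
Why: Gold-catalysed alkyne oxidation places the N-oxide oxygen on the ynoate β-carbon (C12) and the resulting α-oxo gold carbene at C7 inserts into the neighbouring O–H bond to close the oxetan-3-one; C13 is untouched and the new C7 centre, formed unselectively, is erased in step 3.

Step 3
Reactants: 5 methyl (4R)-4-ethyl-3-oxooxetane-2-carboxylate; 6 2-(trimethylsilyloxy)buta-1,3-diene
Product: 7 methyl (2R,4E,8R)-8-ethyl-7-oxo-5-(trimethylsilyloxy)-3,6,7,8-tetrahydro-2H-oxocine-2-carboxylate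
Conditions: Ni(cod)2 (10 mol %), PPh3 (25 mol %), 6 (3 equiv), toluene, 70 °C, slow addition of 5; filtration through Et3N-deactivated silica
Reagents that add atoms: none
Why: Proposed new method: zerovalent nickel should couple the strained C12 carbonyl of 5 oxidatively with the silyloxy-substituted double bond of diene 6 (C12–C11 bond) to an oxanickelacycle carrying a π-allyl arm, the nickel alkoxide then undergoes β-carbon elimination across the strained C12–C7 bond (a retro-aldol opening of the four-membered ring that leaves a nickel ester enolate), and C–C reductive elimination joins C7 to the distal allyl terminus C8. The closest known reaction type is the nickel-catalysed formal [4+4] cycloaddition of 1,3-dienes with 3-oxetanones and 3-azetidinones by C–C bond activation, here extended to a 2,4-disubstituted, ester-bearing oxetanone and a 2-silyloxy diene. The oxocene ring is closed by ring expansion, the four-membered ring growing by the four diene carbons, with the last bond made by reductive elimination from a nine-membered allyl nickel enolate. C13 is carried through unchanged, the new C7 centre is set under substrate control cis to the C13 ethyl group (both C7 epimers of 5 converge on one enolate, and a chair-like closure places ester and ethyl pseudo-equatorial), and the ring alkene can only be cis. The step needs cleavage of C12–C7 rather than C12–C13, which the enolate-stabilising ester at C7 secures, bonding of C12 to the diene terminus next to the oxygenated carbon, which the donor silyloxy group secures as for other 2-substituted dienes, and closure at C8 rather than at the fully substituted C10. Diene 6 stands in for chloroprene because a vinyl C–Cl bond would add oxidatively to zerovalent nickel, and its enol ether fixes the position of the later chloroalkene.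

Step 4
Reactants: 7 methyl (2R,4E,8R)-8-ethyl-7-oxo-5-(trimethylsilyloxy)-3,6,7,8-tetrahydro-2H-oxocine-2-carboxylate
Product: 8 methyl (2R,4E,7R,8R)-8-ethyl-7-hydroxy-5-(trimethylsilyloxy)-3,6,7,8-tetrahydro-2H-oxocine-2-carboxylate
Conditions: LiBH(s-Bu)3 (1.1 equiv), THF, −78 °C; aq NaHCO3 (no oxidative work-up)
Reagents that add atoms: none
Why: Substrate-controlled ketone reduction in which the bulky hydride should attack C12 from the ring face opposite the adjacent C13 ethyl group (Felkin–Anh sense for an α-alkoxy ketone), giving the 12,13-cis alcohol while ester and silyl enol ether stay intact at −78 °C.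

Step 5
Reactants: 8 methyl (2R,4E,7R,8R)-8-ethyl-7-hydroxy-5-(trimethylsilyloxy)-3,6,7,8-tetrahydro-2H-oxocine-2-carboxylate
Product: 9 methyl (2R,4E,7R,8R)-7-(tert-butyldimethylsilyloxy)-8-ethyl-5-(trimethylsilyloxy)-3,6,7,8-tetrahydro-2H-oxocine-2-carboxylate
Conditions: TBSOTf, 2,6-lutidine, CH2Cl2, −78 °C
Reagents that add atoms: tert-butyldimethylsilyl triflate, CC(C)(C)[Si](C)(C)OS(=O)(=O)C(F)(F)F
Why: Standard silylation of a secondary alcohol with a silyl triflate and a hindered base, which creates no stereocentre and leaves enol ether and ester untouched.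

Step 6
Reactants: 9 methyl (2R,4E,7R,8R)-7-(tert-butyldimethylsilyloxy)-8-ethyl-5-(trimethylsilyloxy)-3,6,7,8-tetrahydro-2H-oxocine-2-carboxylate
Product: 11 methyl (2R,4E,7R,8R)-7-(tert-butyldimethylsilyloxy)-8-ethyl-5-(trifluoromethylsulfonyloxy)-3,6,7,8-tetrahydro-2H-oxocine-2-carboxylate, via caesium enolate 10 (not isolated)
Conditions: CsF, PhNTf2, DME, rt
Reagents that add atoms: N-phenylbis(trifluoromethanesulfonimide), O=S(=O)(N(c1ccccc1)S(=O)(=O)C(F)(F)F)C(F)(F)F
Why: Fluoride cleaves only the labile enol Si–O bond and the enolate 10 is triflated on oxygen before it can equilibrate, so this regiospecific silyl enol ether to enol triflate conversion keeps the C9=C10 position fixed in step 3.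

Step 7
Reactants: 11 methyl (2R,4E,7R,8R)-7-(tert-butyldimethylsilyloxy)-8-ethyl-5-(trifluoromethylsulfonyloxy)-3,6,7,8-tetrahydro-2H-oxocine-2-carboxylate
Product: 12 methyl (2R,4E,7R,8R)-7-(tert-butyldimethylsilyloxy)-5-chloro-8-ethyl-3,6,7,8-tetrahydro-2H-oxocine-2-carboxylate
Conditions: Ni(cod)2 (10 mol %), LiCl (3 equiv), DMA/THF, rt
Reagents that add atoms: lithium chloride, [Li+].[Cl-]
Why: Nickel-catalysed halogen exchange of an enol triflate, in which oxidative addition of zerovalent nickel into the C10–O bond, triflate-to-chloride exchange at divalent nickel and C–Cl reductive elimination should give the alkenyl chloride with the ring-cis alkene retained.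

Step 8
Reactants: 12 methyl (2R,4E,7R,8R)-7-(tert-butyldimethylsilyloxy)-5-chloro-8-ethyl-3,6,7,8-tetrahydro-2H-oxocine-2-carboxylate
Product: 14 (2R,4E,7R,8R)-7-(tert-butyldimethylsilyloxy)-5-chloro-8-ethyl-3,6,7,8-tetrahydro-2H-oxocine-2-carbaldehyde, via diisobutylaluminium hemiacetal 13 (not isolated)
Conditions: i-Bu2AlH (1.1 equiv), CH2Cl2, −78 °C; aq potassium sodium tartrate
Reagents that add atoms: none
Why: Partial reduction of an α-alkoxy ester with i-Bu2AlH at −78 °C stops at the tetrahedral hemiacetal 13, which releases the aldehyde only on work-up, and the C7 centre should survive if the aldehyde is used at once.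

Step 9
Reactants: 14 (2R,4E,7R,8R)-7-(tert-butyldimethylsilyloxy)-5-chloro-8-ethyl-3,6,7,8-tetrahydro-2H-oxocine-2-carbaldehyde
Product: 16 (1S,2S)-1-[(2R,4E,7R,8R)-7-(tert-butyldimethylsilyloxy)-5-chloro-8-ethyl-3,6,7,8-tetrahydro-2H-oxocin-2-yl]-2-chlorobut-3-en-1-ol, via O-diisopinocampheylborinate 15 (not isolated)
Conditions: allyl chloride, (+)-B-methoxydiisopinocampheylborane, LiN(c-Hex)2 (from c-Hex2NH, n-BuLi), Et2O, −95 °C; BF3·OEt2; 14, −95 °C; H2O2, pH 7 buffer, MeOH, 0 °C
Reagents that add atoms: allyl chloride, C=CCCl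
Why: γ-Chloroallylboration through a closed chair (Zimmerman–Traxler) transition state, in which the Z-configured chloroallyl unit gives the 5,6-syn chlorohydrin and the isopinocampheyl groups from (−)-α-pinene should direct attack to the aldehyde face that gives 6S and hence 5S under reagent control.

Step 10
Reactants: 16 (1S,2S)-1-[(2R,4E,7R,8R)-7-(tert-butyldimethylsilyloxy)-5-chloro-8-ethyl-3,6,7,8-tetrahydro-2H-oxocin-2-yl]-2-chlorobut-3-en-1-ol
Product: 17 (1S,2S)-1-[(2R,4E,7R,8R)-7-(tert-butyldimethylsilyloxy)-5-chloro-8-ethyl-3,6,7,8-tetrahydro-2H-oxocin-2-yl]-2-chlorobut-3-en-1-yl acetate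
Conditions: Ac2O, pyridine, DMAP (cat.), CH2Cl2, 0 °C
Reagents that add atoms: acetic anhydride, CC(=O)OC(C)=O
Why: Standard acylation of a secondary alcohol under nucleophilic catalysis, which affects no stereocentre and is mild enough that the chlorohydrin should not close to an epoxide first.

Step 11
Reactants: 18 ethynyltriisopropylsilane; 19 vinyl bromide
Product: 20 (but-3-en-1-yn-1-yl)triisopropylsilane
Conditions: Pd(PPh3)2Cl2 (2 mol %), CuI (4 mol %), Et3N, THF, 0 °C to rt
Reagents that add atoms: none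
Why: Sonogashira coupling of a terminal alkyne with vinyl bromide should give the silyl-capped conjugated enyne needed as metathesis partner.

Step 12
Reactants: 17 (1S,2S)-1-[(2R,4E,7R,8R)-7-(tert-butyldimethylsilyloxy)-5-chloro-8-ethyl-3,6,7,8-tetrahydro-2H-oxocin-2-yl]-2-chlorobut-3-en-1-yl acetate; 20 (but-3-en-1-yn-1-yl)triisopropylsilane
Product: 21 (1S,2S,3Z)-1-[(2R,4E,7R,8R)-7-(tert-butyldimethylsilyloxy)-5-chloro-8-ethyl-3,6,7,8-tetrahydro-2H-oxocin-2-yl]-2-chloro-6-(triisopropylsilyl)hex-3-en-5-yn-1-yl acetate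
Conditions: second-generation Grubbs catalyst (10 mol %), 20 (5 equiv), CH2Cl2, 40 °C
Reagents that add atoms: none
Why: Cross-metathesis of a terminal alkene with a silyl-capped conjugated enyne, which favours the Z-enyne kinetically because the slim alkynyl group is tolerated cis in the ruthenacyclobutane and the product re-enters metathesis slowly, while the hindered, electron-poor ring chloroalkene should not react.

Step 13
Reactants: 21 (1S,2S,3Z)-1-[(2R,4E,7R,8R)-7-(tert-butyldimethylsilyloxy)-5-chloro-8-ethyl-3,6,7,8-tetrahydro-2H-oxocin-2-yl]-2-chloro-6-(triisopropylsilyl)hex-3-en-5-yn-1-yl acetate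
Product: 22 (1S,2S,3Z)-2-chloro-1-[(2R,4E,7R,8R)-5-chloro-8-ethyl-7-hydroxy-3,6,7,8-tetrahydro-2H-oxocin-2-yl]hex-3-en-5-yn-1-yl acetate
Conditions: Bu4NF (3 equiv), AcOH (3 equiv), THF, 0 °C to rt
Reagents that add atoms: none
Why: Fluoride-mediated cleavage of the C(sp)–Si and O–Si bonds, with acetic acid buffering so that the acetate and the allylic chloride should not suffer from base.

Step 14
Reactants: 22 (1S,2S,3Z)-2-chloro-1-[(2R,4E,7R,8R)-5-chloro-8-ethyl-7-hydroxy-3,6,7,8-tetrahydro-2H-oxocin-2-yl]hex-3-en-5-yn-1-yl acetate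
Product: 24 (1S,2S,3Z)-2-chloro-1-[(2R,4E,7S,8R)-7-bromo-5-chloro-8-ethyl-3,6,7,8-tetrahydro-2H-oxocin-2-yl]hex-3-en-5-yn-1-yl acetate, via alkoxyphosphonium bromide 23 (not isolated)
Conditions: CBr4, (n-Oct)3P, toluene, 70 °C
Reagents that add atoms: carbon tetrabromide, BrC(Br)(Br)Br
Why: Appel-type bromination in which the C12 alcohol is activated as the alkoxyphosphonium salt 23 and displaced by bromide in an SN2 step with inversion, turning the 12R alcohol into the 12S bromide trans to the ethyl group.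

**Compound list**

1 | propanal | CCC=O | starting material
2 | methyl propiolate | C#CC(=O)OC | starting material
3 | methyl 3-(methylzincio)prop-2-ynoate | C[Zn]C#CC(=O)OC | intermediate
4 | methyl (4R)-4-hydroxyhex-2-ynoate | CC[C@@H](O)C#CC(=O)OC | intermediate
5 | methyl (4R)-4-ethyl-3-oxooxetane-2-carboxylate (both C2 epimers) | CC[C@H]1OC(C(=O)OC)C1=O | intermediate
6 | 2-(trimethylsilyloxy)buta-1,3-diene | C=CC(=C)O[Si](C)(C)C | starting material
7 | methyl (2R,4E,8R)-8-ethyl-7-oxo-5-(trimethylsilyloxy)-3,6,7,8-tetrahydro-2H-oxocine-2-carboxylate | COC(=O)[C@H]1C/C=C(/O[Si](C)(C)C)CC(=O)[C@@H](CC)O1 | intermediate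
8 | methyl (2R,4E,7R,8R)-8-ethyl-7-hydroxy-5-(trimethylsilyloxy)-3,6,7,8-tetrahydro-2H-oxocine-2-carboxylate | COC(=O)[C@H]1C/C=C(/O[Si](C)(C)C)C[C@@H](O)[C@@H](CC)O1 | intermediate
9 | methyl (2R,4E,7R,8R)-7-(tert-butyldimethylsilyloxy)-8-ethyl-5-(trimethylsilyloxy)-3,6,7,8-tetrahydro-2H-oxocine-2-carboxylate | COC(=O)[C@H]1C/C=C(/O[Si](C)(C)C)C[C@@H](O[Si](C)(C)C(C)(C)C)[C@@H](CC)O1 | intermediate
10 | caesium (2R,4E,7R,8R)-7-(tert-butyldimethylsilyloxy)-8-ethyl-2-(methoxycarbonyl)-3,6,7,8-tetrahydro-2H-oxocin-5-olate | [Cs+].COC(=O)[C@H]1C/C=C(/[O-])C[C@@H](O[Si](C)(C)C(C)(C)C)[C@@H](CC)O1 | intermediate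
11 | methyl (2R,4E,7R,8R)-7-(tert-butyldimethylsilyloxy)-8-ethyl-5-(trifluoromethylsulfonyloxy)-3,6,7,8-tetrahydro-2H-oxocine-2-carboxylate | COC(=O)[C@H]1C/C=C(/OS(=O)(=O)C(F)(F)F)C[C@@H](O[Si](C)(C)C(C)(C)C)[C@@H](CC)O1 | intermediate
12 | methyl (2R,4E,7R,8R)-7-(tert-butyldimethylsilyloxy)-5-chloro-8-ethyl-3,6,7,8-tetrahydro-2H-oxocine-2-carboxylate | COC(=O)[C@H]1C/C=C(/Cl)C[C@@H](O[Si](C)(C)C(C)(C)C)[C@@H](CC)O1 | intermediate
13 | diisobutylaluminium hemiacetal of 12 (O-aluminated methyl hemiacetal at C6, both epimers) | COC(O[Al](CC(C)C)CC(C)C)[C@H]1C/C=C(/Cl)C[C@@H](O[Si](C)(C)C(C)(C)C)[C@@H](CC)O1 | intermediate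
14 | (2R,4E,7R,8R)-7-(tert-butyldimethylsilyloxy)-5-chloro-8-ethyl-3,6,7,8-tetrahydro-2H-oxocine-2-carbaldehyde | O=C[C@H]1C/C=C(/Cl)C[C@@H](O[Si](C)(C)C(C)(C)C)[C@@H](CC)O1 | intermediate
15 | diisopinocampheylborinate of 16 (boron on the C6 oxygen, isopinocampheyl groups from (−)-α-pinene) | C=C[C@H](Cl)[C@@H](OB([C@H]2C[C@H]3C[C@@H]([C@@H]2C)C3(C)C)[C@H]2C[C@H]3C[C@@H]([C@@H]2C)C3(C)C)[C@H]1C/C=C(/Cl)C[C@@H](O[Si](C)(C)C(C)(C)C)[C@@H](CC)O1 | intermediate
16 | (1S,2S)-1-[(2R,4E,7R,8R)-7-(tert-butyldimethylsilyloxy)-5-chloro-8-ethyl-3,6,7,8-tetrahydro-2H-oxocin-2-yl]-2-chlorobut-3-en-1-ol | C=C[C@H](Cl)[C@@H](O)[C@H]1C/C=C(/Cl)C[C@@H](O[Si](C)(C)C(C)(C)C)[C@@H](CC)O1 | intermediate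
17 | (1S,2S)-1-[(2R,4E,7R,8R)-7-(tert-butyldimethylsilyloxy)-5-chloro-8-ethyl-3,6,7,8-tetrahydro-2H-oxocin-2-yl]-2-chlorobut-3-en-1-yl acetate | C=C[C@H](Cl)[C@@H](OC(C)=O)[C@H]1C/C=C(/Cl)C[C@@H](O[Si](C)(C)C(C)(C)C)[C@@H](CC)O1 | intermediate
18 | ethynyltriisopropylsilane | C#C[Si](C(C)C)(C(C)C)C(C)C | starting material
19 | vinyl bromide | C=CBr | starting material
20 | (but-3-en-1-yn-1-yl)triisopropylsilane | C=CC#C[Si](C(C)C)(C(C)C)C(C)C | intermediate
21 | (1S,2S,3Z)-1-[(2R,4E,7R,8R)-7-(tert-butyldimethylsilyloxy)-5-chloro-8-ethyl-3,6,7,8-tetrahydro-2H-oxocin-2-yl]-2-chloro-6-(triisopropylsilyl)hex-3-en-5-yn-1-yl acetate | CC(C)[Si](C#C/C=C\[C@H](Cl)[C@@H](OC(C)=O)[C@H]1C/C=C(/Cl)C[C@@H](O[Si](C)(C)C(C)(C)C)[C@@H](CC)O1)(C(C)C)C(C)C | intermediate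
22 | (1S,2S,3Z)-2-chloro-1-[(2R,4E,7R,8R)-5-chloro-8-ethyl-7-hydroxy-3,6,7,8-tetrahydro-2H-oxocin-2-yl]hex-3-en-5-yn-1-yl acetate | C#C/C=C\[C@H](Cl)[C@@H](OC(C)=O)[C@H]1C/C=C(/Cl)C[C@@H](O)[C@@H](CC)O1 | intermediate
23 | C12 alkoxy(tri-n-octyl)phosphonium bromide of 22 | C#C/C=C\[C@H](Cl)[C@@H](OC(C)=O)[C@H]1C/C=C(/Cl)C[C@@H](O[P+](CCCCCCCC)(CCCCCCCC)CCCCCCCC)[C@@H](CC)O1.[Br-] | intermediate
24 | (1S,2S,3Z)-2-chloro-1-[(2R,4E,7S,8R)-7-bromo-5-chloro-8-ethyl-3,6,7,8-tetrahydro-2H-oxocin-2-yl]hex-3-en-5-yn-1-yl acetate (CNP0228902.1) | C#C/C=C\[C@H](Cl)[C@@H](OC(C)=O)[C@H]1C/C=C(/Cl)C[C@H](Br)[C@@H](CC)O1 | target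

**Step count and risks**

Total step count: 14. Longest linear sequence: 13 steps (steps 1–10 and 12–14; step 11 makes the metathesis partner).

Steps most likely to fail:

1. Step 3 (Proposed new method). What may go wrong: β-carbon elimination on the C13 side instead of the C7 side; closure onto the oxygenated allyl terminus instead of C8; diene oligomerisation outrunning the carbonyl coupling; loss of C7 control through equilibration of the nickel enolate. Fallback with known reactions, setting out from 5 and returning at 12: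
   - Indium-mediated Barbier addition of 2,3-dichloropropene (In powder, THF/H2O) to the C12 ketone of 5 should give methyl (4R)-3-(2-chloroprop-2-en-1-yl)-4-ethyl-3-hydroxyoxetane-2-carboxylate F1.
   - Catalytic DBU at 0 °C triggers retro-aldol opening of this strained β-hydroxy ester to the acyclic keto ether methyl 2-{[(3R)-6-chloro-4-oxohept-6-en-3-yl]oxy}acetate F2.
   - Felkin–Anh reduction with LiBH(s-Bu)3 gives the syn alcohol methyl 2-{[(3R,4R)-6-chloro-4-hydroxyhept-6-en-3-yl]oxy}acetate F3.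
   - TBSOTf/2,6-lutidine gives methyl 2-{[(3R,4R)-4-(tert-butyldimethylsilyloxy)-6-chlorohept-6-en-3-yl]oxy}acetate F4.
   - Enolisation with LiN(SiMe3)2 and alkylation with allyl iodide gives methyl 2-{[(3R,4R)-4-(tert-butyldimethylsilyloxy)-6-chlorohept-6-en-3-yl]oxy}pent-4-enoate F5 as both epimers at the new centre.
   - Ring-closing metathesis (second-generation Grubbs catalyst, dilute CH2Cl2, 40 °C) between the allyl and 2-chloroallyl groups closes the oxocene to 12 together with its C7 epimer, methyl (2S,4E,7R,8R)-7-(tert-butyldimethylsilyloxy)-5-chloro-8-ethyl-3,6,7,8-tetrahydro-2H-oxocine-2-carboxylate F6.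
   - NaOMe in MeOH should equilibrate F6 to the 2,8-cis ester 12, where the route is rejoined.

2. Step 12. What may go wrong: slow turnover of the terminal alkene, which carries an allylic chloride, and erosion of the Z-selectivity by secondary metathesis. Fallback, setting out from 17 and returning at 21:
   - Dihydroxylation of the terminal alkene (OsO4 cat., N-methylmorpholine N-oxide; the electron-poor, trisubstituted ring chloroalkene should be slower) gives (1S,2S)-1-[(2R,4E,7R,8R)-7-(tert-butyldimethylsilyloxy)-5-chloro-8-ethyl-3,6,7,8-tetrahydro-2H-oxocin-2-yl]-2-chloro-3,4-dihydroxybutyl acetate F7.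
   - NaIO4 cleaves it to the aldehyde (1S,2R)-1-[(2R,4E,7R,8R)-7-(tert-butyldimethylsilyloxy)-5-chloro-8-ethyl-3,6,7,8-tetrahydro-2H-oxocin-2-yl]-2-chloro-3-oxopropyl acetate F8.
   - Stork–Zhao olefination ((iodomethyl)triphenylphosphonium iodide, NaN(SiMe3)2, THF, −78 °C) gives the vinyl iodide (1S,2S,3Z)-1-[(2R,4E,7R,8R)-7-(tert-butyldimethylsilyloxy)-5-chloro-8-ethyl-3,6,7,8-tetrahydro-2H-oxocin-2-yl]-2-chloro-4-iodobut-3-en-1-yl acetate F9.
   - Sonogashira coupling with 18 (Pd(PPh3)4, CuI, Et3N) should give 21 with retention of the Z geometry.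

3. Step 4. What may go wrong: hydrolysis of the trimethylsilyl enol ether, or its migration into conjugation with the C12 ketone, during reduction and work-up. Fallback, setting out from 7 and returning at 11:
   - The reduction is run as in step 4 but worked up with aqueous citric acid, so that the enol ether is hydrolysed on purpose and methyl (2R,7R,8R)-8-ethyl-7-hydroxy-5-oxooxocane-2-carboxylate F10 is isolated.
   - Silylation (TBSOTf, 2,6-lutidine) gives methyl (2R,7R,8R)-7-(tert-butyldimethylsilyloxy)-8-ethyl-5-oxooxocane-2-carboxylate F11.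
   - Kinetic deprotonation with LiN(SiMe3)2 at −78 °C should occur at the less hindered C9 methylene, away from the silyloxy-bearing side; trapping with N-(5-chloro-2-pyridyl)triflimide gives enol triflate 11. The alkene position is then set by kinetic enolisation instead of being relayed from the diene.

Further compounds
F1 | step 3 | methyl (4R)-3-(2-chloroprop-2-en-1-yl)-4-ethyl-3-hydroxyoxetane-2-carboxylate (mixture at C2 and C3) | CC[C@H]1OC(C(=O)OC)C1(O)CC(Cl)=C
F2 | step 3 | methyl 2-{[(3R)-6-chloro-4-oxohept-6-en-3-yl]oxy}acetate | CC[C@@H](OCC(=O)OC)C(=O)CC(Cl)=C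
F3 | step 3 | methyl 2-{[(3R,4R)-6-chloro-4-hydroxyhept-6-en-3-yl]oxy}acetate | C=C(Cl)C[C@@H](O)[C@@H](CC)OCC(=O)OC
F4 | step 3 | methyl 2-{[(3R,4R)-4-(tert-butyldimethylsilyloxy)-6-chlorohept-6-en-3-yl]oxy}acetate | C=C(Cl)C[C@@H](O[Si](C)(C)C(C)(C)C)[C@@H](CC)OCC(=O)OC
F5 | step 3 | methyl 2-{[(3R,4R)-4-(tert-butyldimethylsilyloxy)-6-chlorohept-6-en-3-yl]oxy}pent-4-enoate (both C2 epimers) | C=C(Cl)C[C@@H](O[Si](C)(C)C(C)(C)C)[C@@H](CC)OC(CC=C)C(=O)OC
F6 | step 3 | methyl (2S,4E,7R,8R)-7-(tert-butyldimethylsilyloxy)-5-chloro-8-ethyl-3,6,7,8-tetrahydro-2H-oxocine-2-carboxylate | COC(=O)[C@@H]1C/C=C(/Cl)C[C@@H](O[Si](C)(C)C(C)(C)C)[C@@H](CC)O1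
F7 | step 12 | (1S,2S)-1-[(2R,4E,7R,8R)-7-(tert-butyldimethylsilyloxy)-5-chloro-8-ethyl-3,6,7,8-tetrahydro-2H-oxocin-2-yl]-2-chloro-3,4-dihydroxybutyl acetate (both C3 epimers) | OCC(O)[C@H](Cl)[C@@H](OC(C)=O)[C@H]1C/C=C(/Cl)C[C@@H](O[Si](C)(C)C(C)(C)C)[C@@H](CC)O1
F8 | step 12 | (1S,2R)-1-[(2R,4E,7R,8R)-7-(tert-butyldimethylsilyloxy)-5-chloro-8-ethyl-3,6,7,8-tetrahydro-2H-oxocin-2-yl]-2-chloro-3-oxopropyl acetate | O=C[C@H](Cl)[C@@H](OC(C)=O)[C@H]1C/C=C(/Cl)C[C@@H](O[Si](C)(C)C(C)(C)C)[C@@H](CC)O1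
F9 | step 12 | (1S,2S,3Z)-1-[(2R,4E,7R,8R)-7-(tert-butyldimethylsilyloxy)-5-chloro-8-ethyl-3,6,7,8-tetrahydro-2H-oxocin-2-yl]-2-chloro-4-iodobut-3-en-1-yl acetate | I/C=C\[C@H](Cl)[C@@H](OC(C)=O)[C@H]1C/C=C(/Cl)C[C@@H](O[Si](C)(C)C(C)(C)C)[C@@H](CC)O1
F10 | step 4 | methyl (2R,7R,8R)-8-ethyl-7-hydroxy-5-oxooxocane-2-carboxylate | COC(=O)[C@H]1CCC(=O)C[C@@H](O)[C@@H](CC)O1
F11 | step 4 | methyl (2R,7R,8R)-7-(tert-butyldimethylsilyloxy)-8-ethyl-5-oxooxocane-2-carboxylate | COC(=O)[C@H]1CCC(=O)C[C@@H](O[Si](C)(C)C(C)(C)C)[C@@H](CC)O1
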